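**Retrosynthetic overview**

1. Both aryl rings are bought as O-benzylvanillic acid 1 (activated as acid chloride 2). The cyclohexane ring with all four stereocentres is bought as (−)-quinic acid 3.
2. Key disconnection: the two ester C–O bonds at O3/O4 are cut back to 2 and a tin-activated cis-diol; the lactone and tin rings are then cut back to 3 and Bu2SnO 4.
3. Forward, 3 + 4 close two rings in one dehydration (C1-carboxyl/O5 γ-lactone and O3/O4 dioxastannolane) to tricycle 5. In the same pot 5 takes up two molecules of 2 (via 6) to give bis-ester lactone 7.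
4. Endgame: hydrogenolysis of both benzyl ethers (8) and acid hydrolysis of the lactone release Burkinabin A 9.
5. Ring order: arenes and carbocycle purchased; lactone and stannolane formed together in step 2; stannolane opened in step 2, lactone opened in step 3.

Assumption: the SMILES is read as 3,4-di-O-vanilloyl-(−)-quinic acid, (1R,3R,4S,5R); quinic acid numbering is used throughout (C1 carries CO2H; 3-OH/4-OH cis; 4-OH/5-OH trans; CO2H cis to 5-OH), "1,5-quinide" means the γ-lactone of C1-CO2H onto O5, and 4-(benzyloxy)-3-methoxybenzoic acid is taken as a catalogue compound.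

**Route**

Step 1
Reactants: 1 4-(benzyloxy)-3-methoxybenzoic acid
Product: 2 4-(benzyloxy)-3-methoxybenzoyl chloride
Conditions: (COCl)2 (1.3 equiv), DMF (cat.), CH2Cl2, 0 °C to rt, 2 h; concentrate, use crude
Reagents that add atoms: oxalyl chloride, O=C(Cl)C(=O)Cl
Why: DMF-catalysed (Vilsmeier-type) acid chloride formation is clean for electron-rich benzoic acids, the benzyl ether is inert, the by-products are gases, and no stereocentre is involved.

Step 2
Reactants: 3 (−)-quinic acid; 4 dibutyltin oxide; 2 4-(benzyloxy)-3-methoxybenzoyl chloride (two molecules)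
Product: 7 3,4-bis-O-[4-(benzyloxy)-3-methoxybenzoyl]-1,5-quinide, via stannylene lactone 5 (not isolated), via chlorostannyl monoester 6 (not isolated)
Conditions: Bu2SnO (1.1 equiv), xylenes, reflux, Dean–Stark, 8 h; cool to 0 °C; 2 (2.4 equiv), 0 °C to 90 °C, 12 h
Reagents that add atoms: none
Why: Proposed new method: the tin carboxylate formed from 3 and Bu2SnO lactonises onto the cis 5-OH under azeotropic water removal and the tin then condenses with the only cis-vicinal diol (O3/O4), so the γ-lactone and the dioxastannolane close in the same dehydration (closest known reactions: Steliou organotin-mediated lactonisation and stannylene acetal formation of cis-diols), after which the two Sn–O bonds are acylated in turn by 2 (equatorial O3 first, axial O4 through the chlorostannyl ether on heating, as in tin-mediated multiple benzoylation of sugars) while the tertiary bridgehead 1-OH carries no tin and is left free; no bond to a stereocentre is broken, so all four centres are those of quinic acid.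

Step 3
Reactants: 7 3,4-bis-O-[4-(benzyloxy)-3-methoxybenzoyl]-1,5-quinide
Product: 9 Burkinabin A, via divanilloylquinide 8 (not isolated)
Conditions: H2 (1 atm), 10% Pd/C, THF/2 M aq HCl (3:1), rt, 4 h; then N2, rt, 3–5 d (HPLC control)
Reagents that add atoms: water, O
Why: Hydrogenolysis removes both aryl benzyl ethers (benzoate esters and methoxy groups are inert) and acid-catalysed hydrolysis then opens the strained bicyclic γ-lactone at the acyl C–O bond, which in dilute aqueous acid lies on the side of the hydroxy acid while the secondary aryl esters neither hydrolyse nor migrate, so C5 and the other centres keep their configuration.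

**Compound list**

1 | 4-(benzyloxy)-3-methoxybenzoic acid (O-benzylvanillic acid) | COc1cc(C(=O)O)ccc1OCc1ccccc1 | starting material
2 | 4-(benzyloxy)-3-methoxybenzoyl chloride | COc1cc(C(=O)Cl)ccc1OCc1ccccc1 | intermediate
3 | (−)-quinic acid, (1S,3R,4S,5R)-1,3,4,5-tetrahydroxycyclohexane-1-carboxylic acid | O[C@H]1[C@H](O)C[C@](O)(C(=O)O)C[C@H]1O | starting material
4 | dibutyltin oxide (Bu2SnO) | CCCC[Sn](=O)CCCC | starting material
5 | 3,4-O-(dibutylstannylene)-1,5-quinide (γ-lactone C1-carboxyl to O5; Bu2Sn bridging the cis O3/O4; free tertiary 1-OH; quinic acid configuration) | CCCC[Sn]1(CCCC)O[C@H]2[C@H]3C[C@](O)(C(=O)O3)C[C@H]2O1 | intermediate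
6 | 3-O-[4-(benzyloxy)-3-methoxybenzoyl]-4-O-(chlorodibutylstannyl)-1,5-quinide | CCCC[Sn](Cl)(CCCC)O[C@H]1[C@H]2C[C@](O)(C(=O)O2)C[C@H]1OC(=O)c1ccc(OCc2ccccc2)c(OC)c1 | intermediate
7 | 3,4-bis-O-[4-(benzyloxy)-3-methoxybenzoyl]-1,5-quinide (esters on the cis O3/O4, free 1-OH, quinic acid configuration) | COc1cc(C(=O)O[C@H]2[C@H]3C[C@](O)(C(=O)O3)C[C@H]2OC(=O)c2ccc(OCc4ccccc4)c(OC)c2)ccc1OCc1ccccc1 | intermediate
8 | 3,4-bis-O-(4-hydroxy-3-methoxybenzoyl)-1,5-quinide (3,4-di-O-vanilloylquinide) | COc1cc(C(=O)O[C@H]2[C@H]3C[C@](O)(C(=O)O3)C[C@H]2OC(=O)c2ccc(O)c(OC)c2)ccc1O | intermediate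
9 | Burkinabin A, (1R,3R,4S,5R)-1,5-dihydroxy-3,4-bis[(4-hydroxy-3-methoxybenzoyl)oxy]cyclohexane-1-carboxylic acid (3,4-di-O-vanilloyl-(−)-quinic acid) | COc1cc(C(=O)O[C@H]2[C@H](O)C[C@](O)(C(=O)O)C[C@H]2OC(=O)c2ccc(O)c(OC)c2)ccc1O | target

**Step count and risks**

Total steps: 3. Longest linear sequence: 3 (1 → 2 → 7 → 9); 2 steps from quinic acid.

Steps most likely to fail, in order of risk:

Step 2 is the main risk. The tin-mediated lactonisation may be incomplete, the second acylation at the axial O4 may stall at 6, or forcing may acylate O1. The fallback sets out from 3 and comes back at 7, separating the two events and dropping tin. Compound 3 is lactonised alone under Brønsted acid (TsOH·H2O cat., toluene/DMF 10:1, reflux, Dean–Stark) to crystalline 1,5-quinide F1. F1 is then acylated with 2 (2.3 equiv) in pyridine/CH2Cl2 with DMAP (0.1 equiv) at 0 °C to rt, where the equatorial 3-OH and the axial 4-OH react ahead of the tertiary bridgehead 1-OH, giving 7.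

Step 3 is the next risk. Residual tin may poison Pd/C, and a slow, incomplete lactone opening would leave polar 8 mixed with polar 9. The fallback sets out from 7 and comes back at 9, reversing the order of events. Compound 7 is hydrolysed first (THF/2 M aq HCl, rt to 40 °C) to 3,4-bis-O-[4-(benzyloxy)-3-methoxybenzoyl]quinic acid F2. This lipophilic acid is separated from unopened 7 by bicarbonate extraction, and 7 is recycled. F2 is then debenzylated under neutral conditions (H2, Pd/C, EtOAc/THF, rt) to 9, so the free phenolic product never sits in acid.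

Step 1 is the least risky; the concern is an impure or partly hydrolysed crude acid chloride carried into the tin step. The fallback sets out from 1 and comes back at 7, using an anhydride as acyl donor instead. Compound 1 with DCC (0.5 equiv, CH2Cl2, rt; urea filtered off) gives 4-(benzyloxy)-3-methoxybenzoic anhydride F3. F3 (2.5 equiv, 90 °C) is added to tin acetal 5 in step 2 in place of 2; stannylene acetals are acylated by anhydrides, the tin leaves as its dicarboxylate, and the product is again 7.

**Further compounds**

F1 | step 2 | 1,5-quinide, (1S,3R,4R,5R)-1,3,4-trihydroxy-6-oxabicyclo[3.2.1]octan-7-one | O[C@H]1[C@H]2C[C@](O)(C(=O)O2)C[C@H]1O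
F2 | step 3 | 3,4-bis-O-[4-(benzyloxy)-3-methoxybenzoyl]quinic acid | COc1cc(C(=O)O[C@H]2[C@H](O)C[C@](O)(C(=O)O)C[C@H]2OC(=O)c2ccc(OCc3ccccc3)c(OC)c2)ccc1OCc1ccccc1
F3 | step 1 | 4-(benzyloxy)-3-methoxybenzoic anhydride | COc1cc(C(=O)OC(=O)c2ccc(OCc3ccccc3)c(OC)c2)ccc1OCc1ccccc1
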